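The ratio of uncatalysed product to target in a finished run is the number to read here. The gas phase is held, so substrate is the limiting reagent, and each mole of it has three entries in the ledger: target, uncatalysed product, substrate left. Both routes take one substrate and one dissolved gas, so these cancel from the ratio of their rates and catalyst concentration remains in it.

in all of them: substrate 0.80 M; gas phase 35 mM (held)
- cedar: catalyst 13 mM; run made earlier
- maple: catalyst 21 mM; run made earlier
- flask: catalyst 9.6 mM; time 15 d

| run | time / d | target / % | substrate / % |
|---|---|---|---|
| cedar | 2.50 | 94.0 | 0.5 |
| cedar | 5.00 | 94.8 | 0 |
| cedar | 8.00 | 94.1 | 0.1 |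
| cedar | 10.0 | 94.2 | 0.3 |
| cedar | 12.0 | 94.8 | 0 |
| cedar | 15.0 | 94.7 | 0.1 |
| cedar | 20.0 | 94.5 | 0.2 |
| maple | 1.04 | 91.1 | 6.3 |
| maple | 3.00 | 97.5 | 0 |
| maple | 5.00 | 96.6 | 0 |
| maple | 8.00 | 96.6 | 0 |
| maple | 10.0 | 96.3 | 0.4 |
| maple | 15.0 | 96.9 | 0 |
| maple | 20.0 | 96.6 | 0.2 |

(each reading ± 0.5 percentage points)

- which holds at 15 d: what has brought the reaction to rest, or that it has not come to rest (forward and back rates have come level / no working catalyst is left / it is still moving / all of the substrate has reacted)
- how much target there is at 15 d, in percent of the substrate charged

- at the start none of the gas is dissolved
- reactions considered so far: gas phase <-> dissolved gas; substrate + dissolved gas + catalyst -> catalyst + target; substrate + dissolved gas -> uncatalysed product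
- the reaction counts as stopped when no species that holds the substrate changes by six tenths of a point or more over the second half of the time

Cedar's last reading books 94.5% as target and 0.2% as substrate, so the remainder, 5.30%, is read as uncatalysed product. Its ratio to target, times cedar's catalyst, gives 0.729 mM. Maple's last reading leaves 3.20% and gives 0.696 mM, close to cedar's although its catalyst differs.

Their mean, 0.712 mM, is a reading that carries the scatter. I call it the crossover catalyst, the catalyst concentration at which the two routes take equal fractions of the charge. The target's fraction is then catalyst over catalyst plus crossover, which for this flask books 93.1%.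

Do the books close in time? Maple's first reading shows 6.3% substrate after 1.04 d. Scaled by catalyst plus crossover, that one reading gives an estimate for this flask: a pseudo-first-order rate of 1.26 /d and a half-life of 0.549 d, so 15 d is about 27.3 half-lives.

The forecast says all of the substrate has reacted and gives 92.7%, a little less than my figure. Its ground: "Both routes use substrate and dissolved gas, so product ratio should scale with catalyst."

The flask gives all of the substrate has reacted and 93.3% target, 0.60 percentage points above the forecast.

    gas phase ⇌ dissolved gas, rate k1*(csat - [dissolved gas]) (kL = 13.0 /h)
    substrate + dissolved gas + catalyst → catalyst + target (k = 160 /M²/h)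
    substrate + dissolved gas → uncatalysed product (k = 0.110 /M/h)

At 15.0 d the ledger of the flask reads substrate 0%, uncatalysed product 6.68%, with catalyst at 100% of its charge, and the drag of the gas crossing, absent from the crossover, changes target by nothing. A neighbouring flask charged with 3.80 mM of catalyst is reckoned the same way: catalyst over catalyst plus 0.712 mM books 84.2% target. That neighbour ends with 84.7% target, 15.3% uncatalysed product and 0.012% substrate left.

The earlier runs and the new flask stem from a simulated flask from invented constants, noise included.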